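**Retrosynthetic overview**
- The target is the ring-closed (hemiketal) tautomer of an achiral 1,4-diaryl-butane-1,3-dione, so the C2 stereocentre can only be secured after ring closure, by resolution.
- The diketone is cut at the CH2–C(=O) bond next to the benzyl carbon: a crossed Claisen joins a methyl aryl ketone enolate and an activated arylacetic acid. Every oxygen is masked as a benzyl ether or ester, so one neutral hydrogenolysis unveils everything.
- The ketone comes from 5-heptylresorcinol (Hoesch acetylation, benzylation); the acid comes from orsellinic acid (perbenzylation, lateral lithiation and carboxylation).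
- Both benzene rings are bought; the only ring formed is the pyranone ring of the chromanone, and it is formed last.

Assumption: the hemiketal carbon is the only stereocentre, is (R) in the given SMILES, can epimerise through the open diketone, and is taken to be stable enough in cold, neutral, aprotic media to be resolved and stored; 5-heptylresorcinol and orsellinic acid are bought.

**Route**

Step 1
Reactants: 1 5-heptylresorcinol (5-heptylbenzene-1,3-diol)
Product: 3 1-(2,4-dihydroxy-6-heptylphenyl)ethan-1-one, via ketiminium chloride 2 (not isolated)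
Conditions: MeCN, ZnCl2, HCl (g), Et2O, 0 °C → rt; then H2O, reflux
Reagents that add atoms: acetonitrile CC#N; water O
Why: Hoesch acylation (Friedel–Crafts type) attacks the ring carbon para to one hydroxyl and ortho to the other, as in the orcinol series, and hydrolysis of the ketiminium salt gives the 2,4-dihydroxy-6-alkyl ketone, the minor 2,6-dihydroxy-4-heptyl isomer being removed on silica; no stereocentre is formed.

Step 2
Reactants: 3 1-(2,4-dihydroxy-6-heptylphenyl)ethan-1-one
Product: 4 1-[2,4-bis(benzyloxy)-6-heptylphenyl]ethan-1-one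
Conditions: BnBr (2.5 equiv), K2CO3, DMF, 70 °C
Reagents that add atoms: benzyl bromide BrCc1ccccc1
Why: Williamson ether synthesis in a dipolar solvent benzylates both phenols, including the hydrogen-bonded ortho one, while carbonate is too weak to enolise the methyl ketone.

Step 3
Reactants: 5 orsellinic acid (2,4-dihydroxy-6-methylbenzoic acid)
Product: 6 benzyl 2,4-bis(benzyloxy)-6-methylbenzoate
Conditions: BnBr (3.5 equiv), K2CO3, DMF, rt → 60 °C
Reagents that add atoms: benzyl bromide BrCc1ccccc1
Why: SN2 alkylation of the carboxylate (fast at rt, which forestalls decarboxylation) followed by Williamson etherification of both phenols gives the perbenzylated toluate.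

Step 4
Reactants: 6 benzyl 2,4-bis(benzyloxy)-6-methylbenzoate
Product: 8 [3,5-bis(benzyloxy)-2-(benzyloxycarbonyl)phenyl]acetic acid, via benzylic lithium species 7 (not isolated)
Conditions: LiN(i-Pr)2 (1.2 equiv), THF, −78 °C; CO2 (g), −78 °C → rt; aq. HCl
Reagents that add atoms: carbon dioxide O=C=O
Why: Lateral lithiation of the ortho-toluate gives an ester-stabilised benzylic anion whose hindered ester resists self-condensation at −78 °C, and carboxylation with excess CO2 gives the homophthalic acid monoester.

Step 5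
Reactants: 4 1-[2,4-bis(benzyloxy)-6-heptylphenyl]ethan-1-one; 8 [3,5-bis(benzyloxy)-2-(benzyloxycarbonyl)phenyl]acetic acid
Product: 11 benzyl 2,4-bis(benzyloxy)-6-{4-[2,4-bis(benzyloxy)-6-heptylphenyl]-2,4-dioxobutyl}benzoate, via lithium enolate 9 (not isolated), via acyl imidazolide 10 (not isolated)
Conditions: 8, 1,1'-carbonyldiimidazole (1.0 equiv), THF, rt, 1 h; 4 (3 equiv), LiN(SiMe3)2 (3 equiv), THF, −78 °C; imidazolide solution added, −78 → −20 °C; aq. HCl
Reagents that add atoms: none
Why: Crossed Claisen condensation of a kinetic methyl ketone enolate with an acyl imidazolide, the standard protocol for homologating arylacetic acids to β-dicarbonyls, in which the two extra equivalents of enolate take up the imidazole N–H and the acidic diketone (surplus 4 is recovered) and the low temperature keeps the diketonate from attacking the hindered ortho benzyl ester; no stereocentre is formed.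

Step 6
Reactants: 11 benzyl 2,4-bis(benzyloxy)-6-{4-[2,4-bis(benzyloxy)-6-heptylphenyl]-2,4-dioxobutyl}benzoate
Product: 13 rac-2-[(5-heptyl-2,7-dihydroxy-4-oxo-3,4-dihydro-2H-chromen-2-yl)methyl]-4,6-dihydroxybenzoic acid, via open-chain diketo acid 12 (not isolated)
Conditions: H2 (1 atm), 10% Pd/C, EtOAc/THF, rt
Reagents that add atoms: none
Why: Neutral hydrogenolysis cleaves the four benzyl ethers and the benzyl ester without acid or base, and the freed ortho hydroxyl adds to the benzyl-side ketone (6-exo-trig hemiketalisation) to give the 2-hydroxychroman-4-one, the form in which the natural product exists; closure of the achiral diketone is uncontrolled, so C2 is formed racemic.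

Step 7
Reactants: 13 rac-2-[(5-heptyl-2,7-dihydroxy-4-oxo-3,4-dihydro-2H-chromen-2-yl)methyl]-4,6-dihydroxybenzoic acid
Product: 14 2-{[(2R)-5-heptyl-2,7-dihydroxy-4-oxo-3,4-dihydro-2H-chromen-2-yl]methyl}-4,6-dihydroxybenzoic acid
Conditions: preparative HPLC on silica-bound amylose tris(3,5-dimethylphenylcarbamate), hexane/i-PrOH/HCO2H 80:20:0.1, 5 °C
Reagents that add atoms: none
Why: Chromatographic resolution on a chiral stationary phase delivers the (R)-enantiomer (assigned by optical rotation and circular dichroism against the natural product), which is where the only stereocentre is fixed; the (S)-enantiomer can be re-equilibrated through the open diketone with a trace of Et3N and re-injected.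

**Compound list**

1 | 5-heptylresorcinol (5-heptylbenzene-1,3-diol), achiral | CCCCCCCc1cc(O)cc(O)c1 | starting material
2 | 1-(2,4-dihydroxy-6-heptylphenyl)ethan-1-iminium chloride, achiral | CCCCCCCc1cc(O)cc(O)c1C(C)=[NH2+].[Cl-] | intermediate (not isolated)
3 | 1-(2,4-dihydroxy-6-heptylphenyl)ethan-1-one, achiral | CCCCCCCc1cc(O)cc(O)c1C(C)=O | intermediate
4 | 1-[2,4-bis(benzyloxy)-6-heptylphenyl]ethan-1-one, achiral | CCCCCCCc1cc(OCc2ccccc2)cc(OCc2ccccc2)c1C(C)=O | intermediate
5 | orsellinic acid (2,4-dihydroxy-6-methylbenzoic acid), achiral | Cc1cc(O)cc(O)c1C(=O)O | starting material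
6 | benzyl 2,4-bis(benzyloxy)-6-methylbenzoate, achiral | Cc1cc(OCc2ccccc2)cc(OCc2ccccc2)c1C(=O)OCc1ccccc1 | intermediate
7 | benzyl 2,4-bis(benzyloxy)-6-(lithiomethyl)benzoate, achiral | [Li]Cc1cc(OCc2ccccc2)cc(OCc2ccccc2)c1C(=O)OCc1ccccc1 | intermediate (not isolated)
8 | [3,5-bis(benzyloxy)-2-(benzyloxycarbonyl)phenyl]acetic acid, achiral | OC(=O)Cc1cc(OCc2ccccc2)cc(OCc2ccccc2)c1C(=O)OCc1ccccc1 | intermediate
9 | lithium 1-[2,4-bis(benzyloxy)-6-heptylphenyl]ethen-1-olate, achiral | CCCCCCCc1cc(OCc2ccccc2)cc(OCc2ccccc2)c1C(=C)O[Li] | intermediate (not isolated)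
10 | benzyl 2,4-bis(benzyloxy)-6-[2-(1H-imidazol-1-yl)-2-oxoethyl]benzoate, achiral | O=C(Cc1cc(OCc2ccccc2)cc(OCc2ccccc2)c1C(=O)OCc1ccccc1)n1ccnc1 | intermediate (not isolated)
11 | benzyl 2,4-bis(benzyloxy)-6-{4-[2,4-bis(benzyloxy)-6-heptylphenyl]-2,4-dioxobutyl}benzoate, achiral | CCCCCCCc1cc(OCc2ccccc2)cc(OCc2ccccc2)c1C(=O)CC(=O)Cc1cc(OCc2ccccc2)cc(OCc2ccccc2)c1C(=O)OCc1ccccc1 | intermediate
12 | 2-[4-(2,4-dihydroxy-6-heptylphenyl)-2,4-dioxobutyl]-4,6-dihydroxybenzoic acid, achiral | CCCCCCCc1cc(O)cc(O)c1C(=O)CC(=O)Cc1cc(O)cc(O)c1C(=O)O | intermediate (not isolated)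
13 | rac-2-[(5-heptyl-2,7-dihydroxy-4-oxo-3,4-dihydro-2H-chromen-2-yl)methyl]-4,6-dihydroxybenzoic acid, racemic at C2 | CCCCCCCc1cc(O)cc2c1C(=O)CC(O)(Cc1cc(O)cc(O)c1C(=O)O)O2 | intermediate
14 | 2-{[(2R)-5-heptyl-2,7-dihydroxy-4-oxo-3,4-dihydro-2H-chromen-2-yl]methyl}-4,6-dihydroxybenzoic acid | CCCCCCCc1cc(O)cc2c1C(=O)C[C@@](O)(Cc1cc(O)cc(O)c1C(=O)O)O2 | target

**Step count and risks**

Total step count: 7. Longest linear sequence: 5 steps (1 → 3 → 4 → 11 → 13 → 14, or equally 5 → 6 → 8 → 11 → 13 → 14).

Most likely to fail, first: step 5. The CH2 of imidazolide 10 is more acidic than the methyl ketone, so proton transfer and ketene formation compete with acylation, and the diketonate can later attack the ortho benzyl ester. The fallback sets out from 4 and 8 and comes back at 13. Ketone 4 is carboxylated with NaH and dibenzyl carbonate (toluene, 80 °C) to benzyl 3-[2,4-bis(benzyloxy)-6-heptylphenyl]-3-oxopropanoate F1. Acid 8 is turned with oxalyl chloride and a drop of DMF in CH2Cl2 into benzyl 2,4-bis(benzyloxy)-6-(2-chloro-2-oxoethyl)benzoate F2. MgCl2 and Et3N in MeCN at 0 °C (soft enolisation) join F1 and F2 at the central carbon to give benzyl 2-[2,4-bis(benzyloxy)-6-heptylbenzoyl]-4-[3,5-bis(benzyloxy)-2-(benzyloxycarbonyl)phenyl]-3-oxobutanoate F3. H2 over Pd/C in EtOAc then removes all six benzyl groups, the diacylacetic acid loses CO2 at room temperature, and the diketo acid 12 closes to 13. This replaces the strongly basic enolate by a doubly stabilised nucleophile.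

Second: step 7. The hemiketal may epimerise through 12 on the column or on concentration, so the separated enantiomer could lose purity. The fallback sets out from 13 and comes back at 14 by a crystallisation-induced dynamic resolution. One equivalent of N,N-dimethyl-1-phenylethylamine (the enantiomer that leads to the (2R)-acid, assigned by a test crystallisation with either one; a tertiary amine, so no enaminone can form) in EtOAc/heptane gives the less soluble salt while the amine keeps the dissolved hemiketal epimerising, so the whole batch can funnel into one diastereomer. If the test salt is N,N-dimethyl-1-phenylethylammonium 2-{[(2R)-5-heptyl-2,7-dihydroxy-4-oxo-3,4-dihydro-2H-chromen-2-yl]methyl}-4,6-dihydroxybenzoate F4, it is collected. If the enantiomer tested instead crystallises with the (S)-acid, the other is used, and by mirror symmetry it must crystallise as N,N-dimethyl-1-phenylethylammonium 2-{[(2R)-5-heptyl-2,7-dihydroxy-4-oxo-3,4-dihydro-2H-chromen-2-yl]methyl}-4,6-dihydroxybenzoate F5. Partition of the salt between cold aq. KHSO4 and EtOAc returns 14.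

Third: step 1. The Hoesch acetylation may give too much of the 2,6-dihydroxy-4-heptyl isomer or a poor yield. The fallback sets out from 1 and comes back at 4, with the regiochemistry fixed by a halogen. BnBr and K2CO3 in DMF give 1,3-bis(benzyloxy)-5-heptylbenzene F6. N-bromosuccinimide in MeCN at 0 °C brominates para to one benzyloxy group and ortho to the heptyl chain to give 1,5-bis(benzyloxy)-2-bromo-3-heptylbenzene F7. n-BuLi in THF at −78 °C gives [2,4-bis(benzyloxy)-6-heptylphenyl]lithium F8, which is acylated with N-methoxy-N-methylacetamide to give 4.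

Further compounds
F1 | step 5 | benzyl 3-[2,4-bis(benzyloxy)-6-heptylphenyl]-3-oxopropanoate | CCCCCCCc1cc(OCc2ccccc2)cc(OCc2ccccc2)c1C(=O)CC(=O)OCc1ccccc1
F2 | step 5 | benzyl 2,4-bis(benzyloxy)-6-(2-chloro-2-oxoethyl)benzoate | ClC(=O)Cc1cc(OCc2ccccc2)cc(OCc2ccccc2)c1C(=O)OCc1ccccc1
F3 | step 5 | benzyl 2-[2,4-bis(benzyloxy)-6-heptylbenzoyl]-4-[3,5-bis(benzyloxy)-2-(benzyloxycarbonyl)phenyl]-3-oxobutanoate | CCCCCCCc1cc(OCc2ccccc2)cc(OCc2ccccc2)c1C(=O)C(C(=O)OCc1ccccc1)C(=O)Cc1cc(OCc2ccccc2)cc(OCc2ccccc2)c1C(=O)OCc1ccccc1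
F4 | step 7 | N,N-dimethyl-1-phenylethylammonium 2-{[(2R)-5-heptyl-2,7-dihydroxy-4-oxo-3,4-dihydro-2H-chromen-2-yl]methyl}-4,6-dihydroxybenzoate (from the amine enantiomer tested; amine stereochemistry not shown here or in F5) | CCCCCCCc1cc(O)cc2c1C(=O)C[C@@](O)(Cc1cc(O)cc(O)c1C(=O)[O-])O2.CC([NH+](C)C)c1ccccc1
F5 | step 7 | N,N-dimethyl-1-phenylethylammonium 2-{[(2R)-5-heptyl-2,7-dihydroxy-4-oxo-3,4-dihydro-2H-chromen-2-yl]methyl}-4,6-dihydroxybenzoate (from the other amine enantiomer) | CCCCCCCc1cc(O)cc2c1C(=O)C[C@@](O)(Cc1cc(O)cc(O)c1C(=O)[O-])O2.CC([NH+](C)C)c1ccccc1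
F6 | step 1 | 1,3-bis(benzyloxy)-5-heptylbenzene | CCCCCCCc1cc(OCc2ccccc2)cc(OCc2ccccc2)c1
F7 | step 1 | 1,5-bis(benzyloxy)-2-bromo-3-heptylbenzene | CCCCCCCc1cc(OCc2ccccc2)cc(OCc2ccccc2)c1Br
F8 | step 1 | [2,4-bis(benzyloxy)-6-heptylphenyl]lithium | CCCCCCCc1cc(OCc2ccccc2)cc(OCc2ccccc2)c1[Li]
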